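The earlier runs and the new flask come from a simulation with constants of no real substance, noise included.

If a trace of impurity destroys catalyst one for one, a recipe is worth what survives that titration, not what was weighed in.

| setting | birch | oak | autumn | spring |
|---|---|---|---|---|
| left-handed substrate | 13 mM | 20 mM | 20 mM | 20 mM |
| right-handed substrate | 13 mM | 20 mM | 20 mM | 20 mM |
| reagent | 2 equiv | 2 equiv | 2.00 equiv | 3.00 equiv |
| precatalyst | 0.05 mol% | 0.1 mol% | 0.05 mol% | 0.05 mol% |
| impurity | 3.5 µM | 3.5 µM | 3.5 µM | 5.0 µM |
| remark | run made earlier | run made earlier |  |  |
| time |  |  | 6.0 min | 6.0 min |

| run | time / s | left-handed product / % | left-handed substrate / % |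
|---|---|---|---|
| birch | 10.0 | 0.3 | 50.0 |
| birch | 15.0 | 0.6 | 50.4 |
| birch | 30.0 | 0.2 | 49.3 |
| birch | 50.0 | 0.5 | 49.8 |
| birch | 80.0 | 0 | 49.7 |
| birch | 120 | 0.4 | 49.4 |
| oak | 10.0 | 0 | 49.3 |
| oak | 25.0 | 0.1 | 49.1 |
| oak | 40.0 | 1.2 | 48.9 |
| oak | 60.0 | 1.8 | 48.2 |
| oak | 90.0 | 3.0 | 47.1 |
| oak | 120 | 5.0 | 44.7 |

(scatter of a reading: 0.5 percentage points)

- the winner by amount of left-handed product, in percent of the left-handed substrate and right-handed substrate together charged; "neither" if no more than 2 percentage points parts them (autumn / spring / neither)
- how much left-handed product is there at the end, in percent of the left-handed substrate and right-handed substrate together charged: autumn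
- how much left-handed product is there at the end, in percent of the left-handed substrate and right-handed substrate together charged: spring

Oak stays near zero at first, an induction period, and reaches 5.0% by 120 s. Birch ends at 0.4%, inside a scatter of 0.5 percentage points. So I reduce each recipe to one number: one minus the impurity charge over the catalyst charge, with the loading counted on the left-handed substrate. Oak gives 82.5% and birch 46.2%. With surviving catalyst and reagent taken at their actual amounts, I reckon oak's rate at 8.46 times birch's, which scales oak's last reading to an estimate of 0.591% for birch.

Autumn's row gives 65.0%, its working share, the fraction of the catalyst charge that outlives the impurity. Spring's gives 50.0%, which is less, but spring carries 3.00 equiv of reagent against 2.00 equiv. No earlier run changes the equivalents of reagent or the charge of impurity, so first order in reagent is my guess. Then, with the impurity consumed and the precatalyst released, I reckon spring's rate at 1.15 times autumn's. That comparison drifts: spring has more impurity to consume, so I expect it to start behind.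

The forecast says 12% for autumn, 15% for spring, and spring as winner, its spring figure set “higher if turnover also uses reagent”. I part from it on the winner. Even on its autumn figure, the full late lead is worth 1.8 points, less than the margin of 2 points, so I say neither.

The flask gives 13.3% for autumn and 13.6% for spring, so the answer is neither.

    reagent + free catalyst + right-handed substrate → free catalyst + right-handed product (k = 3010 M⁻² s⁻¹)
    reagent + free catalyst + left-handed substrate → free catalyst + left-handed product (k = 7760 M⁻² s⁻¹)
    precatalyst → free catalyst (k = 0.00620 s⁻¹)
    free catalyst + impurity → spent catalyst (k = 17800 M⁻¹ s⁻¹)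

At 6.00 min, spring holds free catalyst 39.3% and precatalyst 10.7%, together 50.0% against its working share of 50.0%, and spent catalyst 50.0%. The neighbouring flask is spring with the impurity raised to 0.020 mM. Its working share is −100%, below zero, because the impurity charge is twice the catalyst charge. At 6.00 min it still holds 55.5% of its impurity, its free catalyst is 0.346%, and its left-handed product is 0.761%.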